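**Retrosynthetic overview**

1. The strategy rests on the ketone half: a cis-fused 2′,3′-epoxy-4′-ketone ring (ketal carbon C1′, oxirane C2′–C3′, C4′=O, fused to ring A at C4a′/C8a′) with the oxirane syn to the oxygen bridging C1′ and C1. The C2′–C3′ and C3′–O bonds are cut together (intramolecular Darzens of a C4a′ chloroacetyl group onto a C1′ aldehyde), so this carbocycle and its oxirane form last.
2. The aldehyde comes from a C1′–CH2OTBS arm, the chloroacetyl group from Br/Li exchange at C4a′ and ClCH2C(O)N(OMe)Me. The bromine is set on the small ring A fragment, so the cage is never deprotonated (its C7–H and C4–H are acidic).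
3. The cage (first the five-membered C1–O–C1′ ring, then the 1,3-dioxine ring through the C8 phenol) comes from transketalisation of a C1′ dimethyl ketal. The C8′–C1 bond comes from adding the ring A aryllithium to the C1 ketone of an epoxy tetralone, anti to the C2–C3 oxirane.
4. Epoxy tetralone: Friedel–Crafts acylation and cyclisation build the carbocycle on ring B, then naphthol, quinone monoketal, catalytic asymmetric epoxidation (C2, C3) and oxirane-directed reduction (C4). Ring A fragment: Moriarty oxidation, then directed lithiation/bromination.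
5. Ring order: alcohol-half carbocycle, C2–C3 oxirane, five-membered ketal ring, dioxine ring, ketone-half carbocycle together with the C2′–C3′ oxirane.

Key step: step 25

Remarks:
- Locants follow the target: alcohol half C1–C8a (ring B = arene C4a–C8a), ketone half C1′–C8a′ (ring A = arene C4a′–C8a′). Alcohol-half intermediates are named with these locants.
- Of the two pseudoenantiomeric N-benzyl cinchona salts, the one that gives the (2R,3S)-epoxide 13 is used in step 8.
- Assumption: compounds 1, 2, 17 and 32 are bought.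

**Alcohol half (steps 1–11)**

Step 1
Reactants: 1 2-chloro-1,4-dimethoxybenzene; 2 succinic anhydride
Product: 3 4-(4-chloro-2,5-dimethoxyphenyl)-4-oxobutanoic acid
Conditions: AlCl3 (2.2 equiv), CH2Cl2, 0 °C → rt; aq. HCl
Reagents that add atoms: none
Why: Friedel–Crafts acylation should enter at the only position that is ortho to a methoxy group and para to chlorine, which places chlorine at the future C6 next to the C5 oxygen.

Step 2
Reactants: 3 4-(4-chloro-2,5-dimethoxyphenyl)-4-oxobutanoic acid
Product: 5 6-chloro-5,8-dimethoxy-2,3-dihydronaphthalen-4(1H)-one, via arylbutanoic acid 4 (not isolated)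
Conditions: Et3SiH (2.5 equiv), CF3CO2H, 55 °C; evaporate; (CF3CO)2O, CH2Cl2, 0 °C → rt
Reagents that add atoms: none
Why: Ionic hydrogenation takes the electron-rich aryl ketone down to CH2, and the mixed trifluoroacetic anhydride then closes the ring by intramolecular Friedel–Crafts acylation at the only free position ortho to the chain, so the new carbonyl is C4, peri to the C5 oxygen.

Step 3
Reactants: 5 6-chloro-5,8-dimethoxy-2,3-dihydronaphthalen-4(1H)-one
Product: 6 6-chloro-5,8-dihydroxy-2,3-dihydronaphthalen-4(1H)-one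
Conditions: BBr3 (3 equiv), CH2Cl2, −78 °C → rt; H2O (under argon)
Reagents that add atoms: none
Why: Lewis-acid ether cleavage with BBr3 should free both phenols, which then differ because only the C5 hydroxyl is hydrogen-bonded to the C4 carbonyl.

Step 4
Reactants: 6 6-chloro-5,8-dihydroxy-2,3-dihydronaphthalen-4(1H)-one
Product: 7 8-(allyloxy)-6-chloro-5-hydroxy-2,3-dihydronaphthalen-4(1H)-one
Conditions: allyl bromide (1.05 equiv), K2CO3, acetone, 50 °C
Reagents that add atoms: allyl bromide C=CCBr
Why: Williamson etherification under weak base should take place at the free C8 hydroxyl, since the C5 hydroxyl is chelated to the ketone and flanked by chlorine.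

Step 5
Reactants: 7 8-(allyloxy)-6-chloro-5-hydroxy-2,3-dihydronaphthalen-4(1H)-one
Product: 8 8-(allyloxy)-6-chloro-5-(methoxymethoxy)-2,3-dihydronaphthalen-4(1H)-one
Conditions: NaH, MOMCl, DMF, 0 °C → rt
Reagents that add atoms: chloromethyl methyl ether COCCl
Why: O-alkylation of the sodium phenoxide (acetal ether formation) should cap the chelated C5 phenol with a group that is stable to base, hydride and organolithiums.

Step 6
Reactants: 8 8-(allyloxy)-6-chloro-5-(methoxymethoxy)-2,3-dihydronaphthalen-4(1H)-one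
Product: 11 8-(allyloxy)-6-chloro-5-(methoxymethoxy)naphthalen-4-ol, via lithium enolate 9 (not isolated), via α-selenide 10 (not isolated)
Conditions: LiN(SiMe3)2, THF, −78 °C; PhSeCl (1.0 equiv); then mCPBA, CH2Cl2, −78 °C; i-Pr2NH, → rt
Reagents that add atoms: none
Why: α-Selenenylation of the ketone enolate and selenoxide syn-elimination should give the cross-conjugated naphthalenone, which tautomerises at once to the aromatic naphthol.

Step 7
Reactants: 11 8-(allyloxy)-6-chloro-5-(methoxymethoxy)naphthalen-4-ol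
Product: 12 8-(allyloxy)-6-chloro-1,1-dimethoxy-5-(methoxymethoxy)naphthalen-4(1H)-one
Conditions: PhI(OAc)2, MeOH, 0 °C
Reagents that add atoms: methanol CO
Why: Oxidative dearomatisation of a para-unsubstituted naphthol with the hypervalent iodine diacetate in methanol should give the para-quinone monoketal, with the ketone kept at C4 and the new dimethyl ketal at C1.

Step 8
Reactants: 12 8-(allyloxy)-6-chloro-1,1-dimethoxy-5-(methoxymethoxy)naphthalen-4(1H)-one
Product: 13 (2R,3S)-8-(allyloxy)-6-chloro-2,3-epoxy-1,1-dimethoxy-5-(methoxymethoxy)-2,3-dihydronaphthalen-4(1H)-one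
Conditions: t-BuOOH, N-benzylcinchonidinium or N-benzylcinchoninium chloride (10 mol %, pseudoenantiomer chosen for the (2R,3S)-epoxide), aq. NaOH, toluene, 0 °C; recrystallise
Reagents that add atoms: tert-butyl hydroperoxide CC(C)(C)OO
Why: Weitz–Scheffer nucleophilic epoxidation under chiral phase-transfer catalysis, in which the cinchona ammonium hydroperoxide ion pair should attack one enone face and set C2 and C3 (cis by ring closure), the epoxide being recrystallised to enantiopurity.

Step 9
Reactants: 13 (2R,3S)-epoxy ketone ketal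
Product: 14 (2R,3R,4S)-8-(allyloxy)-6-chloro-2,3-epoxy-1,1-dimethoxy-5-(methoxymethoxy)-1,2,3,4-tetrahydronaphthalen-4-ol
Conditions: i-Bu2AlH, toluene/CH2Cl2, −78 °C; Rochelle salt
Reagents that add atoms: none
Why: Oxirane-directed carbonyl reduction, in which aluminium bound to the epoxide oxygen should deliver hydride to the carbonyl face on the oxirane side, so that the C4 hydroxyl comes out trans to the oxirane.

Step 10
Reactants: 14 (2R,3R,4S)-epoxy alcohol
Product: 15 (2R,3S,4S)-8-(allyloxy)-6-chloro-2,3-epoxy-1,1-dimethoxy-5-(methoxymethoxy)-4-[(triisopropylsilyl)oxy]-1,2,3,4-tetrahydronaphthalene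
Conditions: i-Pr3SiOTf, 2,6-lutidine, CH2Cl2, −78 → 0 °C
Reagents that add atoms: triisopropylsilyl triflate CC(C)[Si](C(C)C)(C(C)C)OS(=O)(=O)C(F)(F)F
Why: Silyl ether formation with the silyl triflate and a hindered base should protect the hindered secondary C4 alcohol with a group that outlasts the later removal of a primary TBS ether.

Step 11
Reactants: 15 TIPS ether ketal
Product: 16 (2R,3S,4S)-8-(allyloxy)-6-chloro-2,3-epoxy-5-(methoxymethoxy)-4-[(triisopropylsilyl)oxy]-3,4-dihydronaphthalen-1(2H)-one
Conditions: 10% aq. (CO2H)2 on SiO2, CH2Cl2, rt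
Reagents that add atoms: water O
Why: Mild acid hydrolysis of the benzylic dimethyl ketal, which is far more labile than the MOM ether, the TIPS ether or the oxirane, should unveil the C1 ketone.

**Ring A fragment (steps 12–18)**

Step 12
Reactants: 17 1-(4-chloro-3-hydroxyphenyl)ethan-1-one
Product: 18 1-[4-chloro-3-(methoxymethoxy)phenyl]ethan-1-one
Conditions: MOMCl, i-Pr2NEt, CH2Cl2, 0 °C → rt
Reagents that add atoms: chloromethyl methyl ether COCCl
Why: MOM ether formation protects the phenol against the oxidant of step 13 and supplies the directing group for the lithiation of step 17.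

Step 13
Reactants: 18 1-[4-chloro-3-(methoxymethoxy)phenyl]ethan-1-one
Product: 19 2-[4-chloro-3-(methoxymethoxy)phenyl]-2,2-dimethoxyethan-1-ol
Conditions: PhI(OAc)2, KOH, MeOH, 0 °C → rt
Reagents that add atoms: methanol CO
Why: Moriarty α-hydroxylation, in which the enolate is oxidised by the hypervalent iodine diacetate and methoxide opens the intermediate methoxy oxirane, should give the α-hydroxy dimethyl ketal (the masked hydroxyacetyl unit C1′–C2′) in one operation.

Step 14
Reactants: 19 2-[4-chloro-3-(methoxymethoxy)phenyl]-2,2-dimethoxyethan-1-ol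
Product: 20 tert-butyl{2-[4-chloro-3-(methoxymethoxy)phenyl]-2,2-dimethoxyethoxy}dimethylsilane
Conditions: TBSCl, imidazole, DMF, rt
Reagents that add atoms: tert-butyldimethylsilyl chloride CC(C)(C)[Si](C)(C)Cl
Why: Silylation of the unhindered primary alcohol should protect it through the organolithium steps.

Step 15
Reactants: 20 TBS ether
Product: 21 {2-[2-bromo-4-chloro-5-(methoxymethoxy)phenyl]-2,2-dimethoxyethoxy}(tert-butyl)dimethylsilane
Conditions: NBS, MeCN, 0 °C → rt
Reagents that add atoms: N-bromosuccinimide O=C1CCC(=O)N1Br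
Why: Electrophilic aromatic bromination should go para to the MOM ether, whose ortho positions carry chlorine or are shielded by the quaternary ketal carbon, which marks the future C8′.

Step 16
Reactants: 21 aryl bromide
Product: 23 tert-butyl{2-[4-chloro-5-(methoxymethoxy)-2-(trimethylsilyl)phenyl]-2,2-dimethoxyethoxy}dimethylsilane, via aryllithium 22 (not isolated)
Conditions: n-BuLi, THF, −78 °C; Me3SiCl
Reagents that add atoms: chlorotrimethylsilane C[Si](C)(C)Cl
Why: Bromine–lithium exchange and silylation should swap the bromine for a trimethylsilyl placeholder that survives the alkyllithium of step 17 and is turned into iodine in step 18.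

Step 17
Reactants: 23 aryl silane
Product: 25 {2-[2-bromo-4-chloro-3-(methoxymethoxy)-6-(trimethylsilyl)phenyl]-2,2-dimethoxyethoxy}(tert-butyl)dimethylsilane, via aryllithium 24 (not isolated)
Conditions: s-BuLi, TMEDA, THF, −78 °C; BrCl2CCCl2Br
Reagents that add atoms: 1,2-dibromotetrachloroethane BrC(Cl)(Cl)C(Cl)(Cl)Br
Why: Directed ortho-metalation should occur at the only position activated by both the MOM ether and the ketal oxygens, and bromination of that aryllithium places the C4a′ bromine without ambiguity.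

Step 18
Reactants: 25 bromo aryl silane
Product: 26 {2-[2-bromo-4-chloro-6-iodo-3-(methoxymethoxy)phenyl]-2,2-dimethoxyethoxy}(tert-butyl)dimethylsilane
Conditions: ICl, NaHCO3, CH2Cl2, −78 → 0 °C
Reagents that add atoms: iodine monochloride ICl
Why: Ipso-iododesilylation of the aryl silane should put iodine exactly at the future C8′, a position that direct iodination cannot reach once the MOM ether is twisted between two halogens.

**Union and endgame (steps 19–27)**

Step 19
Reactants: 26 bromo iodo arene; 16 epoxy ketone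
Product: 28 tertiary alcohol with the C8′–C1 bond (C1–OH cis to the C2–C3 oxirane; ring A carries C4a′–Br and the C1′ dimethyl ketal with CH2OTBS), via aryllithium 27 (not isolated)
Conditions: n-BuLi (1.0 equiv on 26), THF/Et2O, −100 °C; 16, −100 → −78 °C; aq. NH4Cl
Reagents that add atoms: none
Why: Iodine–lithium exchange is much faster than bromine–lithium exchange at −100 °C, and 1,2-addition of the aryllithium to the C1 ketone should occur anti to the adjacent C2–C3 oxirane, which sets C1 with its oxygen cis to the oxirane.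

Step 20
Reactants: 28 tertiary alcohol
Product: 29 C8 phenol of 28
Conditions: Pd(PPh3)4 (5 mol %), morpholine, THF, rt
Reagents that add atoms: none
Why: Zerovalent palladium ionises the aryl allyl ether to a π-allyl complex that morpholine traps (Tsuji–Trost deallylation), which should free the C8 phenol under neutral conditions while the hindered aryl bromide stays intact.

Step 21
Reactants: 29 phenol diol ketal
Product: 31 cage bromide (bicyclic ketal C1–O–C1′ and C8–O–C1′; C4a′–Br; C1′–CH2OTBS; C4–OTIPS; both MOM ethers), via methyl ketal 30 (not isolated)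
Conditions: PPTS (20 mol %), 5 Å molecular sieves, CH2Cl2, rt → 40 °C
Reagents that add atoms: none
Why: Acid-catalysed transketalisation, in which the tertiary C1 hydroxyl should first close the five-membered ring on the C1′ oxocarbenium ion and the C8 phenol then closes the dioxine ring with loss of the second methanol, the configuration at C1′ being dictated by C1 because only one bicyclic ketal can form.

Step 22
Reactants: 31 cage bromide; 32 2-chloro-N-methoxy-N-methylacetamide
Product: 34 cage chloromethyl ketone (C4a′–C(=O)CH2Cl; C1′–CH2OTBS), via aryllithium 33 (not isolated)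
Conditions: t-BuLi (2.1 equiv), THF, −78 °C, 10 min; 32, −78 → −40 °C; aq. NH4Cl
Reagents that add atoms: none
Why: Bromine–lithium exchange with t-BuLi is faster than any deprotonation of the cage at −78 °C, and acylation of the aryllithium by the Weinreb amide stops at the stable chelate, which should give the chloromethyl ketone on work-up.

Step 23
Reactants: 34 cage chloromethyl ketone
Product: 35 primary alcohol (C1′–CH2OH)
Conditions: HF·pyridine, pyridine, THF, 0 °C
Reagents that add atoms: none
Why: Fluoride-mediated desilylation with buffered HF·pyridine should remove the primary TBS ether much faster than the hindered secondary TIPS ether.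

Step 24
Reactants: 35 primary alcohol
Product: 36 cage chloroacetyl aldehyde (C1′–CHO; C4a′–C(=O)CH2Cl)
Conditions: Dess–Martin periodinane, NaHCO3, CH2Cl2, rt
Reagents that add atoms: none
Why: Dess–Martin oxidation of the primary alcohol, which equilibrates with its six-membered hemiketal on the chloro ketone, should give the non-enolisable ketal aldehyde without touching the chloro ketone.

Step 25
Reactants: 36 cage chloroacetyl aldehyde
Product: 38 fully protected target (C5 and C5′ MOM ethers; C4–OTIPS), via aldolate 37 (not isolated)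
Conditions: Cs2CO3, MeCN, 0 °C → rt
Reagents that add atoms: none
Why: Cs2CO3 deprotonates the chloroacetyl CH2 (the aldehyde on the ketal carbon C1′ has no α-hydrogen), the enolate carbon C3′ adds to the aldehyde carbon C2′ in a 6-exo-trig aldol that closes the ketone-half carbocycle (C1′–C2′–C3′–C4′–C4a′–C8a′), and the alkoxide of 37 displaces chloride at C3′ in a 3-exo-tet SN2 that closes the oxirane; this is an intramolecular Darzens condensation of an α-chloro ketone with an aldehyde. The cage holds the C1′–O(aryl) bond axial and the bridging C1′–O–C1 bond near the plane of ring A, so the aldehyde should react with its oxygen anti to the axial C–O bond and the aldolate oxygen at C2′ lands axial on the side of the bridging oxygen. Only the chlorohydrin with this axial oxygen and an anti-periplanar axial chlorine at C3′ can close, and it gives the cis-fused oxirane syn to the bridging oxygen, which sets C2′ (cage control) and C3′ (SN2 inversion, cis fusion forced by the six-membered ring). The aldol step is reversible and the CHCl centre epimerises under carbonate, so the other aldolates should drain through this one. Chemoselectivity rests on the substrate: the aryl ketone has no second α-position (no Favorskii path), the C5′ phenol is capped (no ring closure of a phenoxide onto CH2Cl), and the MOM ethers, the TIPS ether, the ketal and the C2–C3 oxirane are inert to carbonate.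

Step 26
Reactants: 38 fully protected target
Product: 39 C4 TIPS ether of the target (C5–OH and C5′–OH free)
Conditions: Me3SiOTf, 2,2′-bipyridyl, CH2Cl2, 0 °C; then H2O
Reagents that add atoms: none
Why: Silyl triflate/2,2′-bipyridyl cleavage of aryl MOM ethers runs through pyridinium-type intermediates that water hydrolyses, conditions that are essentially non-acidic and should spare both oxiranes, the ketal and the TIPS ether.

Step 27
Reactants: 39 C4 TIPS ether of the target
Product: 40 target CNP0289684.3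
Conditions: Bu4NF, AcOH, THF, 0 °C → rt
Reagents that add atoms: none
Why: Fluoride-mediated desilylation buffered with acetic acid should remove the TIPS ether without base-induced damage to the epoxy ketone or the phenols.

**Compound list**

1 | 2-chloro-1,4-dimethoxybenzene | COc1ccc(OC)c(Cl)c1 | starting material
2 | succinic anhydride | O=C1CCC(=O)O1 | starting material
3 | 4-(4-chloro-2,5-dimethoxyphenyl)-4-oxobutanoic acid | OC(=O)CCC(=O)c1cc(OC)c(Cl)cc1OC | intermediate
4 | 4-(4-chloro-2,5-dimethoxyphenyl)butanoic acid | OC(=O)CCCc1cc(OC)c(Cl)cc1OC | intermediate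
5 | 6-chloro-5,8-dimethoxy-2,3-dihydronaphthalen-4(1H)-one | O=C1CCCc2c(OC)cc(Cl)c(OC)c12 | intermediate
6 | 6-chloro-5,8-dihydroxy-2,3-dihydronaphthalen-4(1H)-one | O=C1CCCc2c(O)cc(Cl)c(O)c12 | intermediate
7 | 8-(allyloxy)-6-chloro-5-hydroxy-2,3-dihydronaphthalen-4(1H)-one | O=C1CCCc2c(OCC=C)cc(Cl)c(O)c12 | intermediate
8 | 8-(allyloxy)-6-chloro-5-(methoxymethoxy)-2,3-dihydronaphthalen-4(1H)-one | O=C1CCCc2c(OCC=C)cc(Cl)c(OCOC)c12 | intermediate
9 | lithium enolate of 8 (C3=C4–OLi) | [Li]OC1=CCCc2c(OCC=C)cc(Cl)c(OCOC)c12 | intermediate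
10 | 3-(phenylselanyl) derivative of 8 (racemic) | O=C1C([Se]c3ccccc3)CCc2c(OCC=C)cc(Cl)c(OCOC)c12 | intermediate
11 | 8-(allyloxy)-6-chloro-5-(methoxymethoxy)naphthalen-4-ol | Oc1cccc2c(OCC=C)cc(Cl)c(OCOC)c12 | intermediate
12 | 8-(allyloxy)-6-chloro-1,1-dimethoxy-5-(methoxymethoxy)naphthalen-4(1H)-one | O=C1C=CC(OC)(OC)c2c(OCC=C)cc(Cl)c(OCOC)c12 | intermediate
13 | (2R,3S)-8-(allyloxy)-6-chloro-2,3-epoxy-1,1-dimethoxy-5-(methoxymethoxy)-2,3-dihydronaphthalen-4(1H)-one | C=CCOc1cc(Cl)c(OCOC)c2c1C(OC)(OC)[C@@H]1O[C@@H]1C2=O | intermediate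
14 | (2R,3R,4S)-8-(allyloxy)-6-chloro-2,3-epoxy-1,1-dimethoxy-5-(methoxymethoxy)-1,2,3,4-tetrahydronaphthalen-4-ol (OH trans to oxirane) | C=CCOc1cc(Cl)c(OCOC)c2c1C(OC)(OC)[C@@H]1O[C@@H]1[C@H]2O | intermediate
15 | (2R,3S,4S)-4-O-triisopropylsilyl ether of 14 | C=CCOc1cc(Cl)c(OCOC)c2c1C(OC)(OC)[C@@H]1O[C@@H]1[C@H]2O[Si](C(C)C)(C(C)C)C(C)C | intermediate
16 | (2R,3S,4S)-8-(allyloxy)-6-chloro-2,3-epoxy-5-(methoxymethoxy)-4-[(triisopropylsilyl)oxy]-3,4-dihydronaphthalen-1(2H)-one | C=CCOc1cc(Cl)c(OCOC)c2c1C(=O)[C@@H]1O[C@@H]1[C@H]2O[Si](C(C)C)(C(C)C)C(C)C | intermediate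
17 | 1-(4-chloro-3-hydroxyphenyl)ethan-1-one | CC(=O)c1ccc(Cl)c(O)c1 | starting material
18 | 1-[4-chloro-3-(methoxymethoxy)phenyl]ethan-1-one | CC(=O)c1ccc(Cl)c(OCOC)c1 | intermediate
19 | 2-[4-chloro-3-(methoxymethoxy)phenyl]-2,2-dimethoxyethan-1-ol | OCC(OC)(OC)c1ccc(Cl)c(OCOC)c1 | intermediate
20 | tert-butyl{2-[4-chloro-3-(methoxymethoxy)phenyl]-2,2-dimethoxyethoxy}dimethylsilane | CC(C)(C)[Si](C)(C)OCC(OC)(OC)c1ccc(Cl)c(OCOC)c1 | intermediate
21 | {2-[2-bromo-4-chloro-5-(methoxymethoxy)phenyl]-2,2-dimethoxyethoxy}(tert-butyl)dimethylsilane | CC(C)(C)[Si](C)(C)OCC(OC)(OC)c1cc(OCOC)c(Cl)cc1Br | intermediate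
22 | aryllithium from 21 (Li in place of Br) | [Li]c1cc(Cl)c(OCOC)cc1C(OC)(OC)CO[Si](C)(C)C(C)(C)C | intermediate
23 | tert-butyl{2-[4-chloro-5-(methoxymethoxy)-2-(trimethylsilyl)phenyl]-2,2-dimethoxyethoxy}dimethylsilane | CC(C)(C)[Si](C)(C)OCC(OC)(OC)c1cc(OCOC)c(Cl)cc1[Si](C)(C)C | intermediate
24 | aryllithium from 23 (Li between the MOM ether and the ketal carbon) | [Li]c1c(OCOC)c(Cl)cc([Si](C)(C)C)c1C(OC)(OC)CO[Si](C)(C)C(C)(C)C | intermediate
25 | {2-[2-bromo-4-chloro-3-(methoxymethoxy)-6-(trimethylsilyl)phenyl]-2,2-dimethoxyethoxy}(tert-butyl)dimethylsilane | CC(C)(C)[Si](C)(C)OCC(OC)(OC)c1c(Br)c(OCOC)c(Cl)cc1[Si](C)(C)C | intermediate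
26 | {2-[2-bromo-4-chloro-6-iodo-3-(methoxymethoxy)phenyl]-2,2-dimethoxyethoxy}(tert-butyl)dimethylsilane | CC(C)(C)[Si](C)(C)OCC(OC)(OC)c1c(Br)c(OCOC)c(Cl)cc1I | intermediate
27 | aryllithium from 26 (Li in place of I) | [Li]c1cc(Cl)c(OCOC)c(Br)c1C(OC)(OC)CO[Si](C)(C)C(C)(C)C | intermediate
28 | coupled tertiary alcohol (C8′–C1 bond; C1–OH cis to the C2–C3 oxirane, C4–OTIPS trans to it; C8–O-allyl; ring A with C4a′–Br and C1′ dimethyl ketal) | C=CCOc1cc(Cl)c(OCOC)c2c1[C@](c1cc(Cl)c(OCOC)c(Br)c1C(OC)(OC)CO[Si](C)(C)C(C)(C)C)(O)[C@@H]1O[C@@H]1[C@H]2O[Si](C(C)C)(C(C)C)C(C)C | intermediate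
29 | C8 phenol of 28 | Oc1cc(Cl)c(OCOC)c2c1[C@](c1cc(Cl)c(OCOC)c(Br)c1C(OC)(OC)CO[Si](C)(C)C(C)(C)C)(O)[C@@H]1O[C@@H]1[C@H]2O[Si](C(C)C)(C(C)C)C(C)C | intermediate
30 | five-membered cyclic methyl ketal (C1–O–C1′ closed, C1′–OMe, C8–OH free; C1′ epimers) | Oc1cc(Cl)c(OCOC)c2c1[C@]4(OC(OC)(CO[Si](C)(C)C(C)(C)C)c3c(Br)c(OCOC)c(Cl)cc34)[C@@H]1O[C@@H]1[C@H]2O[Si](C(C)C)(C(C)C)C(C)C | intermediate
31 | cage bromide (C4a′–Br; C1′–CH2OTBS; C4–OTIPS; C5 and C5′ OMOM; configuration at C1′, C1, C2, C3, C4 as in the target) | Brc1c(OCOC)c(Cl)cc3c1[C@@]2(Oc4cc(Cl)c(OCOC)c5c4[C@]3(O2)[C@@H]2O[C@@H]2[C@H]5O[Si](C(C)C)(C(C)C)C(C)C)CO[Si](C)(C)C(C)(C)C | intermediate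
32 | 2-chloro-N-methoxy-N-methylacetamide | CON(C)C(=O)CCl | starting material
33 | C4a′ aryllithium from 31 | [Li]c1c(OCOC)c(Cl)cc3c1[C@@]2(Oc4cc(Cl)c(OCOC)c5c4[C@]3(O2)[C@@H]2O[C@@H]2[C@H]5O[Si](C(C)C)(C(C)C)C(C)C)CO[Si](C)(C)C(C)(C)C | intermediate
34 | cage chloromethyl ketone (C4a′–C(=O)CH2Cl; C1′–CH2OTBS) | ClCC(=O)c1c(OCOC)c(Cl)cc3c1[C@@]2(Oc4cc(Cl)c(OCOC)c5c4[C@]3(O2)[C@@H]2O[C@@H]2[C@H]5O[Si](C(C)C)(C(C)C)C(C)C)CO[Si](C)(C)C(C)(C)C | intermediate
35 | cage chloromethyl ketone primary alcohol (C1′–CH2OH) | ClCC(=O)c1c(OCOC)c(Cl)cc3c1[C@@]2(Oc4cc(Cl)c(OCOC)c5c4[C@]3(O2)[C@@H]2O[C@@H]2[C@H]5O[Si](C(C)C)(C(C)C)C(C)C)CO | intermediate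
36 | cage chloroacetyl aldehyde (C1′–CHO; C4a′–C(=O)CH2Cl) | ClCC(=O)c1c(OCOC)c(Cl)cc3c1[C@@]2(Oc4cc(Cl)c(OCOC)c5c4[C@]3(O2)[C@@H]2O[C@@H]2[C@H]5O[Si](C(C)C)(C(C)C)C(C)C)C=O | intermediate
37 | cesium aldolate (C2′–O axial on the side of the bridging oxygen, C3′–Cl trans to it) | [Cs+].O=C1c2c(OCOC)c(Cl)cc3c2[C@@]2(Oc4cc(Cl)c(OCOC)c5c4[C@]3(O2)[C@@H]2O[C@@H]2[C@H]5O[Si](C(C)C)(C(C)C)C(C)C)[C@H]([O-])[C@H]1Cl | intermediate
38 | fully protected target (C5 and C5′ OMOM; C4–OTIPS) | O=C1c2c(OCOC)c(Cl)cc3c2[C@@]2(Oc4cc(Cl)c(OCOC)c5c4[C@]3(O2)[C@@H]2O[C@@H]2[C@H]5O[Si](C(C)C)(C(C)C)C(C)C)[C@@H]2O[C@H]12 | intermediate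
39 | C4 TIPS ether of the target | O=C1c2c(O)c(Cl)cc3c2[C@@]2(Oc4cc(Cl)c(O)c5c4[C@]3(O2)[C@@H]2O[C@@H]2[C@H]5O[Si](C(C)C)(C(C)C)C(C)C)[C@@H]2O[C@H]12 | intermediate
40 | CNP0289684.3 | O=C1c2c(O)c(Cl)cc3c2[C@@]2(Oc4cc(Cl)c(O)c5c4[C@]3(O2)[C@@H]2O[C@@H]2[C@H]5O)[C@@H]2O[C@H]12 | target

**Step count and risk**

Total step count: 27. Longest linear sequence: 20 steps (steps 1–11, then 19–27); the ring A branch (steps 12–18) joins at step 19.

Steps most likely to fail:

1. Step 25 (key step). The aldol may stay reversible without oxirane closure, closure may occur on the other face, or the base may degrade the chloro ketone. Fallback: setting out from 36, SmI2 in THF at −78 °C should give an intramolecular Reformatsky-type aldol to the β-hydroxy ketone F1. Mesylation (MsCl, Et3N) and elimination with DBU should give the ketal enone F2. Weitz–Scheffer epoxidation (t-BuOOH, DBU) should attack anti to the axial C1′–O(aryl) bond, and the route comes back at 38.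

2. Step 19. Facial selectivity may be poor because the bulky C4–OTIPS group lies on the face that the aryl group must take, and addition to the hindered ketone may be incomplete. Fallback: setting out from 14, ketal hydrolysis (aq. oxalic acid on SiO2) should give the free hydroxy epoxy ketone F3. Its lithium alkoxide (LiN(SiMe3)2, −78 °C) is then treated with aryllithium 27, so that the small alkoxide on the lower face guides the aryl group to that face and gives the diol F4. Silylation of the secondary C4 hydroxyl only (i-Pr3SiOTf, 2,6-lutidine, −78 °C) comes back at 28.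

3. Step 9. Facial selectivity may be poor if hydride attacks anti to the oxirane, which would give the cis alcohol. Fallback: setting out from 13, Luche reduction (NaBH4, CeCl3·7H2O, MeOH, −78 °C) should deliberately give the cis-epoxy alcohol F5. Mitsunobu inversion with 4-nitrobenzoic acid (PPh3, DIAD) should give the trans 4-nitrobenzoate F6, and methanolysis (K2CO3, MeOH) comes back at 14.

**Further compounds**

F1 | step 25 | cage β-hydroxy ketone (C2′–OH, C3′H2; C2′ epimers) | O=C1c2c(OCOC)c(Cl)cc3c2[C@@]2(Oc4cc(Cl)c(OCOC)c5c4[C@]3(O2)[C@@H]2O[C@@H]2[C@H]5O[Si](C(C)C)(C(C)C)C(C)C)C(O)C1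
F2 | step 25 | cage ketal enone (C2′=C3′) | O=C1c2c(OCOC)c(Cl)cc3c2[C@@]2(Oc4cc(Cl)c(OCOC)c5c4[C@]3(O2)[C@@H]2O[C@@H]2[C@H]5O[Si](C(C)C)(C(C)C)C(C)C)C=C1
F3 | step 19 | 8-(allyloxy)-6-chloro-2,3-epoxy-4-hydroxy-5-(methoxymethoxy)-3,4-dihydronaphthalen-1(2H)-one (OH trans to oxirane) | C=CCOc1cc(Cl)c(OCOC)c2c1C(=O)[C@@H]1O[C@@H]1[C@H]2O
F4 | step 19 | coupled C1,C4-diol (28 without the TIPS group) | C=CCOc1cc(Cl)c(OCOC)c2c1[C@](c1cc(Cl)c(OCOC)c(Br)c1C(OC)(OC)CO[Si](C)(C)C(C)(C)C)(O)[C@@H]1O[C@@H]1[C@H]2O
F5 | step 9 | cis-epoxy alcohol (C4 epimer of 14) | C=CCOc1cc(Cl)c(OCOC)c2c1C(OC)(OC)[C@@H]1O[C@@H]1[C@@H]2O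
F6 | step 9 | 4-nitrobenzoate of 14 (ester trans to oxirane) | C=CCOc1cc(Cl)c(OCOC)c2c1C(OC)(OC)[C@@H]1O[C@@H]1[C@H]2OC(=O)c1ccc(cc1)[N+](=O)[O-]
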